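**Plan**
- Retrosynthesis: remove the two formyl groups (Rieche), then the C7'–isobutyl bond (allylsilane on a benzylic cation), then cut aryl–C7' and aryl O–C1 together, which amounts to inserting a 3,5-dioxygenated aryne between the tertiary alkoxide on C1 and the formyl group on C4 of a 1β-hydroxyaromadendrane-4β-carbaldehyde.
- Enabling feature: O–C1 and C7'–C4 are cis-1,3 on the cyclopentane (C1–C5–C4) and end on adjacent aromatic carbons, so the oxepane ring (O, C1, C5, C4, C7', two aromatic C) can be zipped by O-arylation followed by addition of the ortho aryl anion to the aldehyde.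
- Terpene part: cut the cyclopentene at C4=C5 (McMurry) and C1–C2 (Michael) back to a bicyclo[5.1.0]octanone, made from (+)-2-carene by hydroboration/oxidation and a one-carbon ring expansion.
- Forward order: cyclopropane (bought) → seven-membered carbocycle → cyclopentene → quaternary C4 (ene) → C1–OH (directed hydroboration) → oxepane (aryne annulation) → isobutyl → formyl groups.
- Stereochemistry: C6/C7 from (+)-2-carene; C10 by hydroboration anti to the CMe2 bridge; H-1 (relay) by Michael addition anti to the 10-methyl; C4 by the suprafacial ene reaction; C1/C5 by hydroxyl-delivered syn hydroboration; C7' by attack on the bridged benzylic cation from the face of the C5 bridge.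

Key step: step 11

Remark: aromadendrane numbering is used for the terpene part (C1 and C5 ring-fusion carbons, C4 the methyl-bearing cyclopentane carbon, C6/C7 cyclopropane CH, C10 the CHMe carbon, C11 the CMe2 carbon), C7' is the benzylic carbon and β is the face of C11; hydroxy aldehyde 14 is drawn open because its lactol would be a strained 2-oxabicyclo[2.2.1]heptane, and 3,5-bis(benzyloxy)phenol is taken as a catalogue compound.

Step 1
Reactants: 1 (+)-2-carene
Product: 3 2-isocaranol, via bis(2-isocaranyl)borane 2 (not isolated)
Conditions: BH3·THF (0.55 equiv), THF, 0 °C; then NaOH, H2O2, 0 °C → rt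
Reagents that add atoms: hydrogen peroxide (OO)
Why: hydroboration–oxidation, in which borane adds syn from the face away from the CMe2 bridge with boron on the less substituted C2, so the new hydrogen on the methyl-bearing carbon (the later C10) is anti to the bridge and the methyl group is left syn to it.

Step 2
Reactants: 3 2-isocaranol
Product: 4 2-isocaranone
Conditions: Dess–Martin periodinane, NaHCO3, CH2Cl2, 0 °C
Reagents that add atoms: none
Why: Dess–Martin oxidation of the secondary cyclopropylcarbinol under buffered, non-basic conditions should leave the enolisable methyl-bearing α-centre untouched.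

Step 3
Reactants: 4 2-isocaranone
Product: 6 4,8,8-trimethylbicyclo[5.1.0]octan-2-one, via silyl ketone 5 (not isolated)
Conditions: Me3SiCHN2, Sc(OTf)3 (5 mol %), CH2Cl2, −40 °C; then K2CO3 (cat.), MeOH
Reagents that add atoms: trimethylsilyldiazomethane (C[Si](C)(C)C=[N+]=[N-])
Why: Lewis-acid-catalysed diazoalkane homologation (Tiffeneau–Demjanov-type ring expansion), in which the CHMe carbon should migrate with retention because a cyclopropane ring carbon is the poorer migrating group and the product keeps the cyclopropyl–carbonyl conjugation, so the methyl stereocentre (C10) ends β to the carbonyl and can no longer epimerise.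

Step 4
Reactants: 6 4,8,8-trimethylbicyclo[5.1.0]octan-2-one
Product: 9 4,8,8-trimethyl-3-(3-oxobutyl)bicyclo[5.1.0]octan-2-one, via lithium enolate 7 (not isolated), via silyl diketone 8 (not isolated)
Conditions: LiN(iPr)2, THF, −78 °C; 3-(trimethylsilyl)but-3-en-2-one, −78 → −40 °C; then KF (cat.), MeOH, 0 °C; aq. NH4Cl
Reagents that add atoms: 3-(trimethylsilyl)but-3-en-2-one (CC(=O)C(=C)[Si](C)(C)C)
Why: Michael addition in the Stork–Ganem variant, where the enolate can form only towards the CH2 group (the other α-carbon is a cyclopropane CH) and is attacked anti to the neighbouring methyl group and to the CMe2 bridge, which sets C1 with its hydrogen on the β face.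

Step 5
Reactants: 9 4,8,8-trimethyl-3-(3-oxobutyl)bicyclo[5.1.0]octan-2-one
Product: 10 10-epi-α-gurjunene
Conditions: TiCl3(DME)1.5, Zn(Cu), DME, reflux, slow addition
Reagents that add atoms: none
Why: intramolecular McMurry coupling of the 1,5-diketone closes the cyclopentene at C4=C5 without creating a stereocentre, the titanium-bound cyclopropyl ketyl being expected to couple faster than it ring-opens.

Step 6
Reactants: 10 10-epi-α-gurjunene
Product: 11 4β-(hydroxymethyl)-10-epi-aromadendr-1(5)-ene
Conditions: (CH2O)n, Me2AlCl, CH2Cl2, −78 → 0 °C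
Reagents that add atoms: formaldehyde (C=O)
Why: Me2AlCl-promoted carbonyl-ene reaction with monomeric formaldehyde set free from paraformaldehyde, in which C–C bond formation at the less hindered C4 (charge developing at the cyclopropyl-substituted C5) is coupled to suprafacial transfer of H-1 from the β face, so the hydroxymethyl group enters β and the double bond moves to C1=C5.

Step 7
Reactants: 11 4β-(hydroxymethyl)-10-epi-aromadendr-1(5)-ene
Product: 13 4β-(hydroxymethyl)-10-epi-aromadendran-1β-ol, via cyclic alkoxyborane 12 (not isolated)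
Conditions: BH3·THF (1.1 equiv), THF, 0 °C → rt; then NaOH, H2O2, 50 °C
Reagents that add atoms: hydrogen peroxide (OO)
Why: hydroxyl-directed hydroboration–oxidation, in which the alkoxyborane formed at the β-CH2OH group delivers B–H syn across C1=C5 from the β face with boron on C1 (six-membered oxaborinane; C5 is the neopentyl, cyclopropyl-stabilised end), which sets the 1β-OH and the 5β-H.

Step 8
Reactants: 13 4β-(hydroxymethyl)-10-epi-aromadendran-1β-ol
Product: 14 1β-hydroxy-10-epi-aromadendrane-4β-carbaldehyde
Conditions: Dess–Martin periodinane (1.1 equiv), NaHCO3, CH2Cl2, 0 °C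
Reagents that add atoms: none
Why: Dess–Martin oxidation takes the primary alcohol to the aldehyde while the tertiary alcohol cannot be oxidised and the aldehyde, having a quaternary α-carbon, cannot enolise.

Step 9
Reactants: 15 3,5-bis(benzyloxy)phenol
Product: 16 3,5-bis(benzyloxy)-2-bromophenol
Conditions: N-bromosuccinimide, CH2Cl2, −78 °C
Reagents that add atoms: N-bromosuccinimide (BrN1C(=O)CCC1=O)
Why: electrophilic aromatic bromination should go ortho to the free hydroxyl group, the position between the two benzyloxy groups being the more hindered one.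

Step 10
Reactants: 16 3,5-bis(benzyloxy)-2-bromophenol
Product: 19 3,5-bis(benzyloxy)-2-(trimethylsilyl)phenyl trifluoromethanesulfonate, via aryl silyl ether 17 (not isolated), via lithium phenoxide 18 (not isolated)
Conditions: (Me3Si)2NH, THF, 65 °C; evaporate; n-BuLi, THF, −100 → −80 °C; Tf2O, −100 → −78 °C
Reagents that add atoms: hexamethyldisilazane (C[Si](C)(C)N[Si](C)(C)C), trifluoromethanesulfonic anhydride (O=S(=O)(OS(=O)(=O)C(F)(F)F)C(F)(F)F)
Why: O-silylation, bromine–lithium exchange with migration of silicon from oxygen to carbon (retro-Brook rearrangement) and triflation of the phenoxide, the standard route to ortho-silylaryl triflates.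

Step 11
Reactants: 14 1β-hydroxy-10-epi-aromadendrane-4β-carbaldehyde; 19 3,5-bis(benzyloxy)-2-(trimethylsilyl)phenyl trifluoromethanesulfonate
Product: 23 bridged benzoxepinol, via potassium alkoxide 20 (not isolated), via benzyne 21 (not isolated), via aryl anion 22 (not isolated)
Conditions: KH (1.1 equiv), THF, 0 °C; then 19 (1.2 equiv, syringe pump), KF, 18-crown-6, THF (0.01 M), 0 °C → rt; aq. NH4Cl
Reagents that add atoms: none
Why: Proposed new method: fluoride-induced 1,2-elimination of 19 gives 3,5-bis(benzyloxy)benzyne 21, to which the tertiary potassium alkoxide 20 adds at the aryne carbon remote from the 3-benzyloxy group (the regiochemistry general for 3-alkoxyarynes), so that the carbanion of 22 sits between the new ether oxygen and a benzyloxy group. This aryl anion adds to the neighbouring formyl carbon C7' in a 7-exo-trig closure that forms the aryl–C7' bond and with it the oxepane ring of the bicyclo[4.2.1] core; the closest known reaction type is the aryne annulation of salicylaldehydes and salicylates to xanthenols and xanthones (and aryne acyl-alkylation), here carried over to an aliphatic cis-1,3-hydroxy aldehyde. The only new stereocentre, the carbinol C7', is not controlled and need not be, since both epimers give the same benzylic cation in step 12. The step needs arylation at the tertiary alkoxide and not at a hemiacetal oxygen, and ring closure faster than protonation of the aryl anion: the strain of the bridged lactol keeps the open alkoxide populated, the cis-1,3 placement of O–C1 and the formyl group on the cyclopentane holds the electrophile next to the carbanion, the aldehyde has no α-hydrogen, and the medium (THF, hydride-derived alkoxide, no amine) offers no acid.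

Step 12
Reactants: 23 bridged benzoxepinol
Product: 24 C7'-(2-methylallyl) bis(benzyl ether)
Conditions: methallyltrimethylsilane (5 equiv), Bi(OTf)3 (5 mol %), CH2Cl2, −40 °C
Reagents that add atoms: methallyltrimethylsilane (CC(=C)C[Si](C)(C)C)
Why: Hosomi–Sakurai-type allylation of the benzylic cation formed from either carbinol epimer (stabilised by the ring ether oxygen and the ortho/para benzyloxy groups), which the silane should attack from the face of the one-carbon bridge C5 (the exo face of the bicyclo[4.2.1] skeleton, anti to the C2–C3 bridge), setting C7'.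

Step 13
Reactants: 24 C7'-(2-methylallyl) bis(benzyl ether)
Product: 25 bis-deformyl target
Conditions: H2 (1 atm), Pd/C, EtOAc–EtOH, rt
Reagents that add atoms: none
Why: catalytic hydrogenation saturates the 1,1-disubstituted alkene to the isobutyl group and hydrogenolyses both benzyl ethers, while the isolated gem-dimethylcyclopropane and the bridgehead alkyl aryl ether should be inert and no stereocentre is formed.

Step 14
Reactants: 25 bis-deformyl target
Product: 26 CNP0189833.2
Conditions: Cl2CHOMe, TiCl4, CH2Cl2, −20 → 0 °C; then 1 M HCl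
Reagents that add atoms: dichloromethyl methyl ether (COC(Cl)Cl), water (O)
Why: Rieche formylation through the titanium phenoxides introduces a formyl group at each of the two remaining ring positions, both of which are ortho to a phenolic oxygen, so no regiochemical choice arises.

**Compound list**
1 | (+)-2-carene, (1S,6R)-3,7,7-trimethylbicyclo[4.1.0]hept-2-ene | CC1=C[C@H]2[C@@H](CC1)C2(C)C | starting material
2 | bis(2-isocaranyl)borane (boron on C2 anti to the CMe2 bridge) | [BH]([C@@H]1[C@@H](C)CC[C@@H]2[C@H]1C2(C)C)[C@@H]1[C@@H](C)CC[C@@H]2[C@H]1C2(C)C | intermediate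
3 | 2-isocaranol, 3,7,7-trimethylbicyclo[4.1.0]heptan-2-ol with OH anti and 3-methyl syn to the CMe2 bridge | C[C@H]1CC[C@@H]2[C@H]([C@@H]1O)C2(C)C | intermediate
4 | 2-isocaranone, 3,7,7-trimethylbicyclo[4.1.0]heptan-2-one with 3-methyl syn to the CMe2 bridge | C[C@H]1CC[C@@H]2[C@H](C1=O)C2(C)C | intermediate
5 | 4,8,8-trimethyl-3-(trimethylsilyl)bicyclo[5.1.0]octan-2-one | C[C@H]1CC[C@@H]2[C@H](C(=O)C1[Si](C)(C)C)C2(C)C | intermediate
6 | 4,8,8-trimethylbicyclo[5.1.0]octan-2-one, 4-methyl syn to the CMe2 bridge | C[C@H]1CC[C@@H]2[C@H](C(=O)C1)C2(C)C | intermediate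
7 | lithium enolate of 6 (C2–OLi, C2=C3) | C[C@H]1CC[C@@H]2[C@H](C(=C1)O[Li])C2(C)C | intermediate
8 | 4,8,8-trimethyl-3-[3-oxo-2-(trimethylsilyl)butyl]bicyclo[5.1.0]octan-2-one | CC(=O)C(C[C@@H]1[C@@H](C)CC[C@@H]2[C@H](C1=O)C2(C)C)[Si](C)(C)C | intermediate
9 | 4,8,8-trimethyl-3-(3-oxobutyl)bicyclo[5.1.0]octan-2-one, side chain anti to the 4-methyl and to the bridge | CC(=O)CC[C@@H]1[C@@H](C)CC[C@@H]2[C@H](C1=O)C2(C)C | intermediate
10 | 10-epi-α-gurjunene (aromadendr-4-ene, 1β-H, 10β-methyl) | C[C@H]1CC[C@@H]2[C@@H](C2(C)C)C3=C(C)CC[C@H]13 | intermediate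
11 | 4β-(hydroxymethyl)-10-epi-aromadendr-1(5)-ene (4α-methyl) | OC[C@@]1(C)CCC2=C1[C@H]1[C@@H](CC[C@@H]2C)C1(C)C | intermediate
12 | cyclic alkoxyborane (1,2-oxaborinane, B–H, boron on C1β, oxygen on C7') | [BH]1OC[C@@]2(C)CC[C@]13[C@@H]2[C@H]1[C@@H](CC[C@@H]3C)C1(C)C | intermediate
13 | 4β-(hydroxymethyl)-10-epi-aromadendran-1β-ol (5β-H) | O[C@]12CC[C@](C)(CO)[C@H]1[C@H]1[C@@H](CC[C@@H]2C)C1(C)C | intermediate
14 | 1β-hydroxy-10-epi-aromadendrane-4β-carbaldehyde (5β-H) | O[C@]12CC[C@](C)(C=O)[C@H]1[C@H]1[C@@H](CC[C@@H]2C)C1(C)C | intermediate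
15 | 3,5-bis(benzyloxy)phenol | Oc1cc(OCc2ccccc2)cc(OCc2ccccc2)c1 | starting material
16 | 3,5-bis(benzyloxy)-2-bromophenol | Oc1cc(OCc2ccccc2)cc(OCc2ccccc2)c1Br | intermediate
17 | [3,5-bis(benzyloxy)-2-bromophenoxy]trimethylsilane | C[Si](C)(C)Oc1cc(OCc2ccccc2)cc(OCc2ccccc2)c1Br | intermediate
18 | lithium 3,5-bis(benzyloxy)-2-(trimethylsilyl)phenoxide | [Li+].[O-]c1cc(OCc2ccccc2)cc(OCc2ccccc2)c1[Si](C)(C)C | intermediate
19 | 3,5-bis(benzyloxy)-2-(trimethylsilyl)phenyl trifluoromethanesulfonate | C[Si](C)(C)c1c(OS(=O)(=O)C(F)(F)F)cc(OCc2ccccc2)cc1OCc1ccccc1 | intermediate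
20 | potassium alkoxide of 14 | [K+].[O-][C@]12CC[C@](C)(C=O)[C@H]1[C@H]1[C@@H](CC[C@@H]2C)C1(C)C | intermediate
21 | 3,5-bis(benzyloxy)benzyne | C1#CC(OCc2ccccc2)=CC(OCc2ccccc2)=C1 | intermediate
22 | potassium aryl anion: 3,5-bis(benzyloxy)phenyl ether of 14 at O–C1, metalated at the ring carbon between the ether oxygen and a benzyloxy group | [K+].[c-]1c(OCc2ccccc2)cc(OCc2ccccc2)cc1O[C@]12CC[C@](C)(C=O)[C@H]1[C@H]1[C@@H](CC[C@@H]2C)C1(C)C | intermediate
23 | bridged benzoxepinol: skeleton of 26 with OH in place of isobutyl on C7' (both epimers), benzyl ethers in place of the phenols, no formyl groups | OC1c2c(OCc3ccccc3)cc(OCc3ccccc3)cc2O[C@]23CC[C@@]1(C)[C@H]2[C@H]1[C@@H](CC[C@@H]3C)C1(C)C | intermediate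
24 | C7'-(2-methylallyl) bis(benzyl ether), C7' configured as in 26 | CC(=C)C[C@H]1c2c(OCc3ccccc3)cc(OCc3ccccc3)cc2O[C@]23CC[C@@]1(C)[C@H]2[C@H]1[C@@H](CC[C@@H]3C)C1(C)C | intermediate
25 | bis-deformyl target (isobutyl, two free phenols) | CC(C)C[C@H]1c2c(O)cc(O)cc2O[C@]23CC[C@@]1(C)[C@H]2[C@H]1[C@@H](CC[C@@H]3C)C1(C)C | intermediate
26 | CNP0189833.2 | CC(C)C[C@H]1c2c(O)c(C=O)c(O)c(C=O)c2O[C@]23CC[C@@]1(C)[C@H]2[C@H]1[C@@H](CC[C@@H]3C)C1(C)C | target

**Step count and risks**
Total step count: 14. Longest linear sequence: 12 (steps 1–8 and 11–14); steps 9–10 make the aryne precursor.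

Step 11 (Proposed new method). What may go wrong: the aryl anion may be protonated before it closes the ring, or the hemiacetal oxygen of the closed lactol form may be arylated in place of the tertiary alkoxide. The fallback separates the two events and closes the ring as an electrophilic substitution; it sets out from diol 13 and comes back at 24. The primary hydroxyl is silylated (t-BuMe2SiCl, imidazole) to the silyl ether F1. The tertiary alcohol is O-arylated with the benzyne from 19 (KH, 0.2 equiv; then 19, KF, 18-crown-6, THF), the remaining free alcohol protonating the aryl anion and regenerating the alkoxide, to give the aryl ether F2. Bu4NF gives the primary alcohol F3 and Dess–Martin oxidation the aldehyde F4. A one-pot intramolecular Friedel–Crafts hydroxyalkylation and Hosomi–Sakurai allylation (Bi(OTf)3, methallyltrimethylsilane, CH2Cl2, −78 °C) then forms the aryl–C7' bond and introduces the methallyl group, giving 24. Its own risk is acid cleavage of the still unbridged tertiary aryl ether.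

Step 6. What may go wrong: stepwise ionisation to the cyclopropylcarbinyl cation at C5 with opening of the cyclopropane or chloride capture, or attack of formaldehyde on the α face. The fallback builds the quaternary centre by an aldol reaction; it sets out from ketone 6 and comes back at 11. The lithium enolate of 6 is alkylated with methyl 4-iodo-2-methylbutanoate to the keto ester F5. LiN(iPr)2 at −78 °C closes the cyclopentane by intramolecular ester-enolate aldol addition to the chelated cis-fused hydroxy ester F6. Burgess dehydration, for which H-1 is the only syn β-hydrogen, gives the unsaturated ester F7, and LiAlH4 reduction gives 11. Its own risks are competing enolisation of the ketone at the hindered tertiary C1 and the configuration at C4, which rests on the chelated transition state.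

Step 7. What may go wrong: intermolecular hydroboration from the more open α face, or boron ending on C5. The fallback delivers both hydrogen and oxygen from the carboxyl group; it sets out from 11 and comes back at 14. Dess–Martin oxidation gives the aldehyde F8 and NaClO2/NaH2PO4/2-methyl-2-butene the acid F9. Acid-catalysed lactonisation (TfOH cat., CH2Cl2, −20 °C) is expected to protonate C5 and close onto C1 on the β face to give the bridged lactone F10. iBu2AlH at −78 °C then gives the lactol F11, the ring-chain tautomer of 14, which KH opens to alkoxide 20 in step 11. Its own risks are protonation at C1 instead, which would give the cyclopropylcarbinyl cation at C5, and the face of protonation at C5.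

**Further compounds**
F1 | step 11 | primary tert-butyldimethylsilyl ether of 13 | O[C@]12CC[C@](C)(CO[Si](C)(C)C(C)(C)C)[C@H]1[C@H]1[C@@H](CC[C@@H]2C)C1(C)C
F2 | step 11 | 3,5-bis(benzyloxy)phenyl ether of F1 at the tertiary oxygen | c1c(OCc2ccccc2)cc(OCc2ccccc2)cc1O[C@]12CC[C@](C)(CO[Si](C)(C)C(C)(C)C)[C@H]1[C@H]1[C@@H](CC[C@@H]2C)C1(C)C
F3 | step 11 | primary alcohol from F2 | c1c(OCc2ccccc2)cc(OCc2ccccc2)cc1O[C@]12CC[C@](C)(CO)[C@H]1[C@H]1[C@@H](CC[C@@H]2C)C1(C)C
F4 | step 11 | aldehyde from F3 | c1c(OCc2ccccc2)cc(OCc2ccccc2)cc1O[C@]12CC[C@](C)(C=O)[C@H]1[C@H]1[C@@H](CC[C@@H]2C)C1(C)C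
F5 | step 6 | methyl 2-methyl-4-(4,8,8-trimethyl-2-oxobicyclo[5.1.0]oct-3-yl)butanoate | COC(=O)C(C)CC[C@@H]1[C@@H](C)CC[C@@H]2[C@H](C1=O)C2(C)C
F6 | step 6 | methyl 5β-hydroxy-10-epi-aromadendrane-4β-carboxylate (1β-H, 4α-methyl) | COC(=O)[C@@]1(C)CC[C@@H]2[C@@H](C)CC[C@@H]3[C@@H](C3(C)C)[C@]12O
F7 | step 6 | methyl 10-epi-aromadendr-1(5)-ene-4β-carboxylate | COC(=O)[C@@]1(C)CCC2=C1[C@H]1[C@@H](CC[C@@H]2C)C1(C)C
F8 | step 7 | 10-epi-aromadendr-1(5)-ene-4β-carbaldehyde | O=C[C@@]1(C)CCC2=C1[C@H]1[C@@H](CC[C@@H]2C)C1(C)C
F9 | step 7 | 10-epi-aromadendr-1(5)-ene-4β-carboxylic acid | OC(=O)[C@@]1(C)CCC2=C1[C@H]1[C@@H](CC[C@@H]2C)C1(C)C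
F10 | step 7 | bridged γ-lactone between the C4β carboxyl group and O–C1β (5β-H) | O=C1O[C@]23CC[C@@]1(C)[C@H]2[C@H]1[C@@H](CC[C@@H]3C)C1(C)C
F11 | step 7 | bridged lactol, ring-chain tautomer of 14 (either configuration at the hemiacetal carbon) | OC1O[C@]23CC[C@@]1(C)[C@H]2[C@H]1[C@@H](CC[C@@H]3C)C1(C)C
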